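The numbers of this flask are invented, and the outcome is calculated.

Slowness was what I looked for first in this flask, in which a solid feeds a stirred tank whose target decays.

solid substrate 0.10 M; enzyme 10 µM; time 40 s

    starting material + enzyme → target + enzyme, rate k1*[starting material]^1.5*[enzyme]/(1 + ([starting material]/Kh1)^1.5) (Kh1 = 27.7 mM, k1 = 1.92 × 10⁵ M⁻¹·⁵ s⁻¹)
    solid substrate ⇌ starting material, rate k2*(cs2 - [starting material]) while solid is left; crystals form when [starting material] > cs2 (cs2 = 0.053 M, k2 = 0.0306 s⁻¹)
    2 starting material → homo dimer (k3 = 0.840 M⁻¹ s⁻¹)
    target → over-reaction product (k4 = 0.0649 s⁻¹)

- a species is counted by the solid substrate in it: one homo dimer counts as two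
- a step written with two of one species runs at k times the square of its concentration and takes two of it each time
- given per volume of solution although it is solid: solid substrate
- at the start none of the solid substrate is in solution
- starting material means what is dissolved; the solid is not counted in it
- run time (flask): 40 s

1. the target standing at 40 s, as a percentage of the solid substrate charged
2. concentration of starting material in solution at 40 s, in percent of saturation

The enzyme could turn over up to 0.00885 M s⁻¹, faster than the 0.00162 M s⁻¹ that dissolution gives at its fastest, so I took dissolution as the rate-limiting step and treated the making of target as a steady feed v. With κ the decay constant of target, 0.0649 s⁻¹, and T its concentration, I integrated the balance of target, and folded the givens into N, the run time t counted in target lifetimes: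

dT/dt = v − κT, so T = (v/κ)(1 − e^(−κt))

N = κt = 2.60

f = T/(vt) = (1 − e^(−N))/N = 0.356

I called f the surviving share: the part of the target made that still stands, for any steady v. Step 2 can deliver 64.9% by 40 s into a solution kept empty, which gave me a rough estimate for y of 23.1%. One number was not enough, since f says nothing of the starting material, so sat stayed open, and step 2 slows as starting material builds up.

The forecast gave a lower y, 17.2%, and a sat of 15.7%, on the ground that “dissolution limits the process and starting material stays low”.

The simulation gave 17.2% and 15.7%. The half-life of target by step 4, 11 s, was short against the 40 s of the run. At 40.0 s this flask held 17.2% target against 26.4% over-reaction product, a standing share of 0.394 beside f of 0.356.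

For the neighbour flask read at 10 s, N is 0.649 and f comes to 0.736. Computed, that flask held 5.34% target and 1.30% over-reaction product, a standing share of 0.804.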